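The pyran ring C of the upper flavan unit (O1–C2–C3–C4–C4a–C8a) is cut at C2–C3 and C4–C4a: C3–C4 becomes an enediol two-carbon unit inserted between an O-aryl oxocarbenium carbon (C2) and the nucleophilic ortho carbon C4a of the phloroglucinol ring A. One cationic [4+2] annulation (oxa-Povarov) of the oxocarbenium ion from a phenol mixed acetal with a (Z)-2-alkoxyvinyl gallate forms both bonds and the cis C2/C3 stereocentres with the 3-O-galloyl group in place. The C4 alkoxy group is a chiral auxiliary that controls the face and then leaves as the trigger for the 4β→8 coupling with benzylated epicatechin gallate.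

Key step: step 7

The route is written for the enantiomer of the auxiliary trans-2-phenylcyclohexanol whose phenyl ring shields the Re face of the acyloxy-bearing alkene carbon of the s-trans (Z)-enol ether. The two enantiomers are equally available. Flavan numbering is used for the upper unit throughout.

Step 1
Reactants: 1 trans-2-phenylcyclohexan-1-ol
Product: 3 allyl trans-2-phenylcyclohexyl ether, via sodium trans-2-phenylcyclohexanolate 2 (not isolated)
Conditions: NaH, THF/DMF, 0 °C; then allyl bromide, Bu4NI (cat.), 0 °C → rt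
Reagents that add atoms: allyl bromide, C=CCBr
Why: Williamson etherification of the secondary alkoxide with a reactive allylic bromide, which leaves both stereocentres of the auxiliary untouched.

Step 2
Reactants: 3 allyl trans-2-phenylcyclohexyl ether
Product: 5 2-[(trans-2-phenylcyclohexyl)oxy]acetaldehyde, via secondary ozonide 4 (not isolated)
Conditions: O3, CH2Cl2, −78 °C; then Me2S, −78 °C → rt
Reagents that add atoms: ozone, [O-][O+]=O
Why: Ozonolysis of the terminal alkene with reductive work-up should give the α-alkoxy aldehyde, the isolated phenyl ring being far less reactive toward ozone at −78 °C.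

Step 3
Reactants: 6 3,4,5-tris(benzyloxy)benzoic acid
Product: 7 3,4,5-tris(benzyloxy)benzoyl chloride
Conditions: (COCl)2, DMF (cat.), CH2Cl2, 0 °C → rt
Reagents that add atoms: oxalyl chloride, ClC(=O)C(=O)Cl
Why: Vilsmeier-type activation of the acid by oxalyl chloride and catalytic DMF gives the acid chloride under conditions to which benzyl ethers are inert.

Step 4
Reactants: 5 2-[(trans-2-phenylcyclohexyl)oxy]acetaldehyde; 7 3,4,5-tris(benzyloxy)benzoyl chloride
Product: 9 (Z)-2-[(trans-2-phenylcyclohexyl)oxy]ethenyl 3,4,5-tris(benzyloxy)benzoate, via potassium (Z)-enolate 8 (not isolated)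
Conditions: KN(SiMe3)2, THF, −78 °C (5 added slowly to the base); then 7, −78 → 0 °C
Reagents that add atoms: none
Why: Inverse addition to the potassium amide should give the potassium-chelated (Z)-enolate (both oxygens cis), and O-acylation of this enolate by the hard aroyl chloride should give the (Z)-enol ester.

Step 5
Reactants: 10 3,4-bis(benzyloxy)benzaldehyde
Product: 11 3,4-bis(benzyloxy)benzaldehyde dimethyl acetal
Conditions: HC(OMe)3, p-TsOH·H2O (cat.), MeOH, rt; Et3N quench
Reagents that add atoms: trimethyl orthoformate, COC(OC)OC; methanol, CO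
Why: Acid-catalysed acetalisation, driven to completion by the orthoformate as water scavenger.

Step 6
Reactants: 11 3,4-bis(benzyloxy)benzaldehyde dimethyl acetal; 12 3,5-bis(benzyloxy)phenol
Product: 15 1,3-bis(benzyloxy)-5-{[3,4-bis(benzyloxy)phenyl](methoxy)methoxy}benzene (racemic mixed O-aryl O-methyl acetal), via α-chloro ether 13 (not isolated), via sodium 3,5-bis(benzyloxy)phenoxide 14 (not isolated)
Conditions: 11, AcCl (1.05 equiv), CH2Cl2, 0 °C → rt, then evaporation; 12, NaH, THF, 0 °C; then 13, −78 → 0 °C; chromatography on Et3N-deactivated silica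
Reagents that add atoms: none
Why: Acetyl chloride should convert the dimethyl acetal into the α-chloro ether (as in the preparation of chloromethyl ethers from formaldehyde acetals), and this hard, oxocarbenium-like electrophile should O-alkylate the sodium phenoxide in a Williamson-type acetal formation; the new stereocentre is racemic and is lost again in step 7.

Step 7
Reactants: 15 1,3-bis(benzyloxy)-5-{[3,4-bis(benzyloxy)phenyl](methoxy)methoxy}benzene; 9 (Z)-2-[(trans-2-phenylcyclohexyl)oxy]ethenyl 3,4,5-tris(benzyloxy)benzoate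
Product: 18 (2R,3R,4R)-5,7-bis(benzyloxy)-2-[3,4-bis(benzyloxy)phenyl]-4-[(trans-2-phenylcyclohexyl)oxy]chroman-3-yl 3,4,5-tris(benzyloxy)benzoate (all-cis 4α-alkoxy cycloadduct), via aryl oxocarbenium triflate 16 (not isolated), via open-chain alkoxycarbenium triflate 17 (not isolated)
Conditions: 15 (1.0 equiv), 9 (2.0 equiv), 2,6-di-tert-butyl-4-methylpyridine (1.2 equiv), 4 Å MS, CH2Cl2, −78 °C, slow addition of Me3SiOTf (1.0 equiv); Et3N quench at −78 °C
Reagents that add atoms: none
Why: Me3SiOTf abstracts the methoxy group of 15 to give the (E)-O-aryl oxocarbenium ion 16, a cationic 2-oxadiene (C4a=C8a–O1+=C2); the alkene carbon of 9 that bears the galloyloxy group, which is β to the stronger ether donor and therefore the nucleophilic terminus, adds to C2 (bond C2–C3), and the alkoxycarbenium ion 17 so formed is captured by the ortho carbon C4a of the symmetric 3,5-dibenzyloxyphenoxy ring (bond C4–C4a), the hindered pyridine taking up the proton. The closest known reaction type is the oxa-Povarov reaction, the formal inverse-electron-demand [4+2] annulation of aryl oxocarbenium ions with alkenes, together with the Povarov reaction of enol ethers. Ring C is closed as the six-membered ring of this [4+2] process, its second bond by a 6-(enolendo)-exo-trig Friedel–Crafts attack of C4a on the C4=O+ carbon. The cis relation of C2 and C3 should follow from the Z geometry of 9 and the E geometry of 16 in the compact endo transition state that places the alkoxy donor under the oxadiene (the topology that puts the 4-alkoxy group cis to the 2-aryl group in Povarov reactions of enol ethers), and the absolute configuration from the appropriate enantiomer of the auxiliary: allylic strain holds the (Z)-enol ether s-trans, the phenyl ring of the 2-phenylcyclohexyl group covers one face, and 16 adds with its Si face to the open Si face of C3 to give 2R,3R, while C4 is formed cis (4α-alkoxy) and its configuration is erased in step 10. The step needs regioselectivity (secured by the ether versus ester donor difference), chemoselectivity against intermolecular Friedel–Crafts alkylation of ring A (secured by excess 9, dilution and slow addition of the silyl triflate) and survival of the ionisable C4 ether (secured because the one equivalent of Me3SiOTf is consumed irreversibly as methoxytrimethylsilane and pyridinium triflate). Minor isomers differ from 18 as diastereomers because of the auxiliary and should be removable by chromatography.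

Step 8
Reactants: 19 (−)-epicatechin
Product: 20 5,7,3',4'-tetra-O-benzyl-(−)-epicatechin
Conditions: BnBr (4.4 equiv), K2CO3, DMF, 0 °C → rt, under Ar
Reagents that add atoms: benzyl bromide, BrCc1ccccc1
Why: Williamson O-benzylation of the four phenols with a mild carbonate base should leave the far less acidic secondary 3-hydroxyl free and the 2R,3R stereocentres untouched.

Step 9
Reactants: 20 5,7,3',4'-tetra-O-benzyl-(−)-epicatechin; 7 3,4,5-tris(benzyloxy)benzoyl chloride
Product: 21 5,7,3',4'-tetra-O-benzyl-(−)-epicatechin 3-O-[3,4,5-tris(benzyloxy)benzoate] (hepta-O-benzyl epicatechin gallate)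
Conditions: 7 (1.5 equiv), DMAP (cat.), pyridine, CH2Cl2, 0 °C → rt
Reagents that add atoms: none
Why: DMAP-catalysed acylation of the only free hydroxyl by the aroyl chloride gives the 3-O-gallate with retention at C3, since the C3–O bond is not touched.

Step 10
Reactants: 18 all-cis 4α-alkoxy cycloadduct; 21 hepta-O-benzyl epicatechin gallate (3 equiv)
Product: 23 tetradeca-O-benzyl-3,3'-di-O-galloylprocyanidin B2 (4β→8 linked; upper unit 2R,3R,4R; lower unit 2R,3R), via flavan-4-yl cation triflate 22 (not isolated)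
Conditions: Me3SiOTf (0.3 equiv), 4 Å MS, CH2Cl2, −78 → −30 °C; Et3N quench
Reagents that add atoms: none
Why: Lewis acid ionisation of the C4 ether gives the benzylic cation stabilised by the ortho and para oxygens of ring A, which is attacked by C8 (the most nucleophilic carbon of the benzylated lower unit) anti to the 3-O-galloyl group, whose carbonyl oxygen can also shield the α face; this sets C4 as 4β (3,4-trans), as in the known flavan-4-yl cation condensations used for procyanidins, and releases the auxiliary 1 for recovery.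

Step 11
Reactants: 23 tetradeca-O-benzyl-3,3'-di-O-galloylprocyanidin B2
Product: 24 3,3'-digalloylprocyanidin B2
Conditions: H2 (1 atm), Pd(OH)2/C, THF/MeOH/H2O, rt
Reagents that add atoms: none
Why: Hydrogenolysis should remove all fourteen benzyl ethers while the gallate esters, the interflavan bond and all five stereocentres stay untouched.

Compound list
1 | trans-2-phenylcyclohexan-1-ol (one enantiomer; auxiliary stereocentres left unspecified in the SMILES of 1 and its derivatives) | OC1CCCCC1c1ccccc1 | starting material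
2 | sodium trans-2-phenylcyclohexanolate | [Na+].[O-]C1CCCCC1c1ccccc1 | intermediate
3 | allyl trans-2-phenylcyclohexyl ether | C=CCOC1CCCCC1c1ccccc1 | intermediate
4 | 3-{[(trans-2-phenylcyclohexyl)oxy]methyl}-1,2,4-trioxolane (secondary ozonide, mixture at the ring carbon) | C1(COC2CCCCC2c2ccccc2)OCOO1 | intermediate
5 | 2-[(trans-2-phenylcyclohexyl)oxy]acetaldehyde | O=CCOC1CCCCC1c1ccccc1 | intermediate
6 | 3,4,5-tris(benzyloxy)benzoic acid | OC(=O)c1cc(OCc2ccccc2)c(OCc2ccccc2)c(OCc2ccccc2)c1 | starting material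
7 | 3,4,5-tris(benzyloxy)benzoyl chloride | ClC(=O)c1cc(OCc2ccccc2)c(OCc2ccccc2)c(OCc2ccccc2)c1 | intermediate
8 | potassium (Z)-2-[(trans-2-phenylcyclohexyl)oxy]ethen-1-olate | [K+].[O-]/C=C\OC1CCCCC1c1ccccc1 | intermediate
9 | (Z)-2-[(trans-2-phenylcyclohexyl)oxy]ethenyl 3,4,5-tris(benzyloxy)benzoate | O=C(O/C=C\OC1CCCCC1c1ccccc1)c1cc(OCc2ccccc2)c(OCc2ccccc2)c(OCc2ccccc2)c1 | intermediate
10 | 3,4-bis(benzyloxy)benzaldehyde | O=Cc1ccc(OCc2ccccc2)c(OCc2ccccc2)c1 | starting material
11 | 3,4-bis(benzyloxy)benzaldehyde dimethyl acetal | COC(OC)c1ccc(OCc2ccccc2)c(OCc2ccccc2)c1 | intermediate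
12 | 3,5-bis(benzyloxy)phenol | Oc1cc(OCc2ccccc2)cc(OCc2ccccc2)c1 | starting material
13 | 1,2-bis(benzyloxy)-4-[chloro(methoxy)methyl]benzene (α-chloro ether) | COC(Cl)c1ccc(OCc2ccccc2)c(OCc2ccccc2)c1 | intermediate
14 | sodium 3,5-bis(benzyloxy)phenoxide | [Na+].[O-]c1cc(OCc2ccccc2)cc(OCc2ccccc2)c1 | intermediate
15 | 1,3-bis(benzyloxy)-5-{[3,4-bis(benzyloxy)phenyl](methoxy)methoxy}benzene (racemic) | COC(Oc1cc(OCc2ccccc2)cc(OCc2ccccc2)c1)c1ccc(OCc2ccccc2)c(OCc2ccccc2)c1 | intermediate
16 | (E)-{[3,4-bis(benzyloxy)phenyl]methylidene}[3,5-bis(benzyloxy)phenyl]oxonium triflate | c1(cc(OCc2ccccc2)cc(OCc2ccccc2)c1)/[O+]=C/c1ccc(OCc2ccccc2)c(OCc2ccccc2)c1.[O-]S(=O)(=O)C(F)(F)F | intermediate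
17 | open-chain alkoxycarbenium triflate (C2–C3 bond formed, 2R,3S; C4=O+ on the auxiliary oxygen) | O=C(O[C@H](C=[O+]C1CCCCC1c1ccccc1)[C@H](Oc1cc(OCc2ccccc2)cc(OCc2ccccc2)c1)c1ccc(OCc2ccccc2)c(OCc2ccccc2)c1)c1cc(OCc2ccccc2)c(OCc2ccccc2)c(OCc2ccccc2)c1.[O-]S(=O)(=O)C(F)(F)F | intermediate
18 | (2R,3R,4R)-5,7-bis(benzyloxy)-2-[3,4-bis(benzyloxy)phenyl]-4-[(trans-2-phenylcyclohexyl)oxy]chroman-3-yl 3,4,5-tris(benzyloxy)benzoate | O=C(O[C@@H]1[C@H](OC2CCCCC2c2ccccc2)c2c(OCc3ccccc3)cc(OCc3ccccc3)cc2O[C@@H]1c1ccc(OCc2ccccc2)c(OCc2ccccc2)c1)c1cc(OCc2ccccc2)c(OCc2ccccc2)c(OCc2ccccc2)c1 | intermediate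
19 | (−)-epicatechin (2R,3R) | O[C@@H]1Cc2c(O)cc(O)cc2O[C@@H]1c1ccc(O)c(O)c1 | starting material
20 | 5,7,3',4'-tetra-O-benzyl-(−)-epicatechin (2R,3R) | O[C@@H]1Cc2c(OCc3ccccc3)cc(OCc3ccccc3)cc2O[C@@H]1c1ccc(OCc2ccccc2)c(OCc2ccccc2)c1 | intermediate
21 | 5,7,3',4'-tetra-O-benzyl-(−)-epicatechin 3-O-[3,4,5-tris(benzyloxy)benzoate] (2R,3R) | O=C(O[C@@H]1Cc2c(OCc3ccccc3)cc(OCc3ccccc3)cc2O[C@@H]1c1ccc(OCc2ccccc2)c(OCc2ccccc2)c1)c1cc(OCc2ccccc2)c(OCc2ccccc2)c(OCc2ccccc2)c1 | intermediate
22 | (2R,3R)-hepta-O-benzyl-3-O-galloylflavan-4-yl cation triflate | O=C(O[C@@H]1[CH+]c2c(OCc3ccccc3)cc(OCc3ccccc3)cc2O[C@@H]1c1ccc(OCc2ccccc2)c(OCc2ccccc2)c1)c1cc(OCc2ccccc2)c(OCc2ccccc2)c(OCc2ccccc2)c1.[O-]S(=O)(=O)C(F)(F)F | intermediate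
23 | tetradeca-O-benzyl-3,3'-di-O-galloylprocyanidin B2 (4β→8) | O=C(O[C@@H]1[C@@H](c2c(OCc4ccccc4)cc(OCc4ccccc4)c3c2O[C@H](c2ccc(OCc4ccccc4)c(OCc4ccccc4)c2)[C@H](OC(=O)c2cc(OCc4ccccc4)c(OCc4ccccc4)c(OCc4ccccc4)c2)C3)c2c(OCc4ccccc4)cc(OCc4ccccc4)cc2O[C@@H]1c1ccc(OCc4ccccc4)c(OCc4ccccc4)c1)c1cc(OCc4ccccc4)c(OCc4ccccc4)c(OCc4ccccc4)c1 | intermediate
24 | 3,3'-digalloylprocyanidin B2 | O=C(O[C@@H]1[C@@H](c2c(O)cc(O)c3c2O[C@H](c2ccc(O)c(O)c2)[C@H](OC(=O)c2cc(O)c(O)c(O)c2)C3)c2c(O)cc(O)cc2O[C@@H]1c1ccc(O)c(O)c1)c1cc(O)c(O)c(O)c1 | target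

Total step count: 11
Longest linear sequence: 6 steps (steps 1, 2, 4, 7, 10, 11)

Steps most likely to fail

Step 7. Intermolecular Friedel–Crafts alkylation of ring A by the oxocarbenium ion may outrun the annulation, the C4 ether of the product may ionise under the reaction conditions, or the auxiliary may fail to differentiate the faces. In that case the annulation is given up and the upper unit is taken from the chiral pool. The fallback sets out from 20, whose doubly activated benzylic C4 is oxidised with DDQ in CH2Cl2 in the presence of 2-ethoxyethanol (CCOCCO). This should give (2R,3R,4S)-5,7-bis(benzyloxy)-2-[3,4-bis(benzyloxy)phenyl]-4-(2-ethoxyethoxy)chroman-3-ol F1, the 4β-ether trans to the 3-hydroxyl. Acylation of F1 with 7 (DMAP, pyridine, CH2Cl2) should give (2R,3R,4S)-4-(2-ethoxyethoxy)-hepta-O-benzyl-epicatechin gallate F2. F2 takes the place of 18 in step 10, ionises to the same cation 22 and comes back to the route at 23.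

Step 4. Self-aldol addition of 5 during deprotonation, C-acylation of the enolate or erosion of the Z geometry may occur. The fallback sets out from 5 and generates the enolate by desilylation instead of deprotonation. Soft enolisation with Me3SiCl and Et3N in MeCN should give (Z)-trimethylsilyl enol ether F3, which is purified to a single geometric isomer. MeLi in THF then cleaves the Si–O bond with retention of geometry to lithium (Z)-enolate F4, and acylation with 7 comes back to the route at 9.

Step 6. C-alkylation of the ambident phenoxide, decomposition of the labile α-chloro ether before it is trapped, or hydrolysis of the mixed acetal on purification may occur. The fallback sets out from 12 and forms the acetal by oxidation instead of substitution. O-alkylation with commercial 3,4-bis(benzyloxy)benzyl chloride (ClCc1ccc(OCc2ccccc2)c(OCc2ccccc2)c1; K2CO3, DMF) should give 3,5-bis(benzyloxy)phenyl 3,4-bis(benzyloxy)benzyl ether F5. Hydride abstraction from its electron-rich benzylic CH2 by DDQ in CH2Cl2, with methanol (CO) as trap and 2,6-dichloropyridine as buffer, then comes back to the route at 15.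

Further compounds
F1 | step 7 | (2R,3R,4S)-5,7-bis(benzyloxy)-2-[3,4-bis(benzyloxy)phenyl]-4-(2-ethoxyethoxy)chroman-3-ol | O[C@@H]1[C@@H](OCCOCC)c2c(OCc3ccccc3)cc(OCc3ccccc3)cc2O[C@@H]1c1ccc(OCc2ccccc2)c(OCc2ccccc2)c1
F2 | step 7 | (2R,3R,4S)-5,7-bis(benzyloxy)-2-[3,4-bis(benzyloxy)phenyl]-4-(2-ethoxyethoxy)chroman-3-yl 3,4,5-tris(benzyloxy)benzoate | O=C(O[C@@H]1[C@@H](OCCOCC)c2c(OCc3ccccc3)cc(OCc3ccccc3)cc2O[C@@H]1c1ccc(OCc2ccccc2)c(OCc2ccccc2)c1)c1cc(OCc2ccccc2)c(OCc2ccccc2)c(OCc2ccccc2)c1
F3 | step 4 | trimethyl{(Z)-2-[(trans-2-phenylcyclohexyl)oxy]ethenyloxy}silane | C[Si](C)(C)O/C=C\OC1CCCCC1c1ccccc1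
F4 | step 4 | lithium (Z)-2-[(trans-2-phenylcyclohexyl)oxy]ethen-1-olate | [Li+].[O-]/C=C\OC1CCCCC1c1ccccc1
F5 | step 6 | 3,5-bis(benzyloxy)phenyl 3,4-bis(benzyloxy)benzyl ether | C(Oc1cc(OCc2ccccc2)cc(OCc2ccccc2)c1)c1ccc(OCc2ccccc2)c(OCc2ccccc2)c1
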